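The readings were computed on assumed constants; the scatter is artificial.

We read the flask at 2.5 d, and the amber and grey runs are what we have to go on.

| setting | amber | grey | flask |
|---|---|---|---|
| left-handed substrate | 1.1 M | 0.80 M | 0.80 M |
| right-handed substrate | 1.1 M | 0.80 M | 0.80 M |
| partner | 1.76 M | 0.88 M | 1.76 M |
| remark | run made earlier | run made earlier |  |
| time |  |  | 2.5 d |

- amber (time / d: left-handed substrate / %, right-handed substrate / %): 0.417: 26.4, 27.4; 1.04: 15.9, 16.7; 2.08: 7.3, 7.0; 3.00: 3.7, 4.2
- grey (time / d: left-handed substrate / %, right-handed substrate / %): 0.417: 31.0, 31.4; 1.04: 21.4, 21.1; 2.08: 11.2, 11.8; 3.00: 6.4, 6.6

(standard deviation of a reading: 0.3 percentage points)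

- part of the left-handed substrate and right-handed substrate charged together that has reacted at 2.5 d
- excess of left-handed product over right-handed product in the product at 2.5 d
- excess of right-handed substrate over left-handed substrate among what is left of the two at 2.5 d

- partner is single-handed; left-handed substrate and right-handed substrate are mirror images of each other, charged as a racemate, each of them at the stated concentration
- what has gone into achiral form counts as reacted
- an excess is the difference of the two amounts in percent of their sum
- an excess is below zero if the other one leads
- the handed part of partner does not stay in what it makes, so the products of the two hands are mirror images too

Read side by side, the left and right columns differ at each time by 1 percentage point at most, against a scatter of 0.3 points. Summed over the times of reading, right-handed substrate leads by 1.84% in amber and by 0.639% in grey. The lead reads larger in amber, which was charged with twice the partner of grey but also with more substrate.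

We suppose that the hands turn into each other through the achiral form, much faster than they react. The partner step then opens a gap between the hands and the exchange closes it, so the excess should equal the difference of the two hands' rates, per unit of substrate, over twice the rate constant with which the exchange closes the gap. If that difference of rates goes with [partner], so does the excess. The excess gain, the substrate excess per molar of partner charged, reads 0.00940 M⁻¹, a rough reading given the scatter. The readings do not give [partner], so charged partner stands in for it, and for the flask the gain gives us 1.65%. The same rule holds a warning: a small excess may come from quick exchange, so we draw no product excess from it, and we reckon no conversion of our own.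

The forecast puts the reacted part at 90.3%, the product excess at 3% and the substrate excess at 1.2%, reasoning that “Left therefore reacts slightly faster”. Its substrate excess stands below ours.

The flask gives 91.2% reacted, a product excess of 98.9% and a substrate excess of 0.844%.

    partner → decomposition product (k = 2.31 × 10⁻⁶ min⁻¹)
    achiral form → waste (k = 0.00288 min⁻¹)
    left-handed substrate ⇌ achiral form (K = 0.230, k = 0.0352 min⁻¹)
    partner + left-handed substrate → left-handed product (k = 0.00147 M⁻¹ min⁻¹)
    right-handed substrate ⇌ achiral form (K = 0.230, k = 0.0352 min⁻¹)
    partner ⇌ dormant form (K = 1.19, k = 0.00229 min⁻¹)
    partner + right-handed substrate → right-handed product (k = 7.60 × 10⁻⁶ M⁻¹ min⁻¹)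

In the flask the relaxation half-life of left-handed substrate and achiral form, by that step alone and both ways together, is 0.0614 h, far shorter than the 0.81 d half-life of left-handed substrate in its partner step at the asked time, while that partner step has 193 times the rate constant of its mirror, the selectivity factor. The excess gain gives 1.65% for the flask against 0.844%, and 2.82% against 1.75% for the neighbour charged with 3.0 M of partner. Per molar of partner itself left at the asked time, dormant form not counted, the flask shows 0.0210 M⁻¹ and that neighbour 0.0209 M⁻¹.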